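**A small charge.** I began from a small charge: this flask held 0.720 M of X against 0.40 M of Z.

| flask | Z | X | remark | time | volume of the second phase over the first |
|---|---|---|---|---|---|
| Friday's | 0.56 M | 0.72 M | run made earlier |  |  |
| Thursday's | 0.88 M | 0.72 M | run made earlier |  |  |
| Wednesday's | 0.40 M | 1.4 M | run made earlier |  |  |
| flask | 0.40 M | 0.720 M |  | 8.0 h | 1.0 |

- Friday's (time / h: L / %): 0.500: 0.5; 1.00: 3.0; 2.00: 5.0; 3.00: 5.6; 6.00: 7.0
- Thursday's (time / h: L / %): 1.33: 3.2; 2.50: 5.9; 4.00: 7.6; 5.00: 5.9; 6.00: 5.7
- Wednesday's (time / h: L / %): 0.500: 2.5; 1.50: 7.9; 3.00: 10.2; 5.00: 9.9; 6.00: 7.2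

(each reading ± 1 percentage point)

- percentages count the Z that a species holds: one J counts as two
- in the second phase: X; everything else is in the first
- charges count per volume of the first phase; a concentration in a rate is the amount of a species over the volume of its own phase; every rate counts per litre of the first phase
- the analysis behind the earlier runs scatters by 1 percentage point, standard deviation
- reactions considered so far: E <-> X; Z + E <-> L; E + L -> Q; 2 Z -> J
- the earlier runs hold the two phases in the same ratio of volumes as the flask asked about

* amount of L in percent of the Z charged, at 50 min, 2.5 h, 5.0 h and 8.0 h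

**The entries.** I kept the books on X and counted what was left of it, not what was made. A mole of X that had crossed became E. Each L holds one E, each Q has taken two, and J holds none.

**The cover.** I called the X charged over twice the Z charged, 90.0% in this flask, the cover. With Q and L as fractions of the Z charged, the books closed as: X left = 1 − (Q + 0.5 L)/cover − [E]/(X charged). In this flask the cover stood below 100%, which made X the limiting reagent for Q, and Q could reach at most 90.0% of the Z charged. On Wednesday's run the cover was 175%, and the highest reading of L was 10.2%. On Thursday's it was 40.9%, and the highest reading was 7.6%.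

**The forecast.** The forecast gave 2%, 5%, 6.4% and 6%, and said that “L then levels off through reversal and E + L → Q”. By my own ledger, L at the forecast's highest value would hold 3.56% of the X charged.

**The result.** The flask gave 2.74%, 7.45%, 8.12% and 7.22%, so the forecast was right within its margin, though lower at each time.

    E ⇌ X, rate k1*([E] - [X]/K1) per volume of the first phase (partition coefficient = 3.10, kL = 4.70 × 10⁻⁵ s⁻¹)
    Z + E ⇌ L (K = 6.40 L mol⁻¹, k = 0.00110 L mol⁻¹ s⁻¹)
    E + L → Q (k = 0.00440 L mol⁻¹ s⁻¹)
    2 Z → J (k = 1.30 × 10⁻⁶ L mol⁻¹ s⁻¹)

**The closing.** At 3.51 h the flask made L 1.08 times as fast as it used L up, each step taken net. At that time L fell back 1.5 times faster than it went on to Q. At 8.00 h, Q at 21.6%, L at 7.22% and [E] at 0.0261 M, entered against the cover, left 68.4% of the X charged still standing as X in this flask. In the flask with twice the X, the cover was 180%, which made Z the limiting reagent for Q, and L stood at 6.82%.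

The readings are calculated with constants of no real substance; scatter was added.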